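(All runs are simulated for substances that don't exist, noise included.)

At 50 °C, over the 80.0 s of the teal run, we watch the substrate disappear, and that run is what we have for judging the new flasks.

| flask | substrate | capture agent | temperature | remark | time |
|---|---|---|---|---|---|
| teal | 0.0055 M | 0.10 mM | 50 °C | run made earlier |  |
| theta | 0.0080 M | 0.300 mM | 50 °C |  | 2.0 min |
| gamma | 0.0050 M | 0.100 mM | 50 °C |  | 2.0 min |
| epsilon | 0.015 M | 0.150 mM | 80 °C |  | 2.0 min |
| alpha | 0.0012 M | 0.100 mM | 50 °C |  | 2.0 min |
| eta | 0.0015 M | 0.150 mM | 70 °C |  | 2.0 min |
| delta | 0.0012 M | 0.100 mM | 30 °C |  | 2.0 min |

- teal (time / s: target / %, substrate / %): 12.0: 29.6, 20.8; 25.0: 46.7, 11.9; 40.0: 57.1, 5.3; 50.0: 61.3, 3.1; 60.0: 62.9, 2.1; 80.0: 65.7, 0.6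

(readings scatter by 0.5 percentage points)

- what was read earlier has a scatter of 0.5 percentage points, one standard deviation
- the earlier runs do not show what temperature does; that part of a forecast is a guess
- no earlier run changes the charge of capture agent; that part of a forecast is a guess

- the flasks by amount of target, in percent of the substrate charged, highest first, at 2.0 min (theta / gamma / epsilon / alpha / eta / delta)
- the same order at 15 min (theta / gamma / epsilon / alpha / eta / delta)
- the amount of target, in percent of the substrate charged of the flask you put first, at 2.0 min
- the amount of target, in percent of the substrate charged of the flask you put last, at 2.0 min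

At the last teal reading the substrate stands at 0.6% and the target at 65.7%, each with a scatter of 0.5 percentage points. Together they leave 33.7% of the charge unaccounted for.

The bench rule for a trapping reagent says that what fails to arrive was caught by the trap. We test this rule by writing the balance of the reagent charged in the smaller amount, assuming that one capture agent holds one unit of substrate. What the capture agent holds plus what remains free equals its charge. In teal, the charge of capture agent over the charge of substrate is 1.82%, and we call this ratio the capture ceiling: the share of the charged substrate that the full charge of capture agent can hold.

The rule stops working here, because this ceiling is far smaller than the gap and covers 5.40% of it. The larger part of the loss must therefore lie elsewhere, and we assume that it grows with [substrate]. This gives our reckoning for one pair of flasks. The ceiling is 2.00% in gamma and 3.75% in theta, so the extra capture agent in theta raises the ceiling by 1.7 points, which is small beside the teal gap. Meanwhile [substrate] in theta is higher than in gamma, so we put gamma above theta. For the flasks at other temperatures, the earlier runs allow us a guess and no more.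

The forecast, which assumes that "the loss scales with substrate/capture agent", gives eta > alpha > theta > gamma > epsilon > delta at 2.0 min and eta > alpha > delta > theta > gamma > epsilon at 15 min, with 87% for its first flask and 45% for its last, and so it differs from us by placing theta above gamma.

The flasks give eta > alpha > gamma > theta > epsilon > delta at 2.0 min and eta > alpha > delta > gamma > theta > epsilon at 15 min, with 89.3% for the first and 42.2% for the last. Gamma reaches 67.7% and theta 57.4% at 2.0 min.

    substrate + target → side product (k = 12.0 M⁻¹ s⁻¹, Ea = 53.0 kJ mol⁻¹)
    substrate ⇌ open intermediate (K = 2.40, k = 0.820 s⁻¹, Ea = 72.0 kJ mol⁻¹, ΔH = −13.0 kJ mol⁻¹)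
    open intermediate → target (k = 0.0500 s⁻¹, Ea = 81.0 kJ mol⁻¹)
    open intermediate + capture agent → trapped intermediate (k = 10.0 M⁻¹ s⁻¹, Ea = 36.0 kJ mol⁻¹)
    (constants at 50 °C)

In theta at 2.00 min, 29.1% of the capture agent is left, so the used part times the ceiling puts the trapped intermediate at 2.66% of the substrate charged, far less than the 39.7% of side product. The flask like delta but with [substrate] = 0.0048 M has 29% of its capture agent left at 2.00 min, and the same balance puts its trapped intermediate at 1.49%. In eta, the main reason for the shortfall of target is the passing of substrate and target into side product: without that step, the target of eta rises from 89.3% to 98.9%.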